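(The earlier runs and the new flask were generated by integration with constants of no real substance; scatter was added.)

The ochre run charged twice as much substrate as reagent, yet at 4.00 h it showed a higher fraction of target than violet did. Before the next flasks we must therefore decide whether the reagent charge has to rise with the substrate charge or can stay as it is.

| flask | substrate | reagent | remark | time |
|---|---|---|---|---|
| violet | 1.8 mM | 7 mM | run made earlier |  |
| ochre | 14 mM | 7 mM | run made earlier |  |
| noon | 1.2 mM | 7.00 mM |  | 6.0 h |
| winter | 3.0 mM | 7.00 mM |  | 6.0 h |
| dawn | 10 mM | 7.00 mM |  | 6.0 h |

- violet (time / h: target / %): 0.333: 7.6; 0.833: 17.3; 2.00: 29.2; 4.00: 38.5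
- ochre (time / h: target / %): 0.333: 7.3; 0.833: 18.1; 2.00: 32.5; 4.00: 43.1

(standard deviation of a reading: 0.5 percentage points)

- "hardly changes" means that all values lie within two and a half points (for a concentration: within two and a half percent of the largest)

* [target] at the end for noon, winter, dawn, in this order
* the shape of the row from first to last (rises, then falls / rises all the way / falls all the way / falls, then rises / hardly changes)

In ochre, reagent is the smaller charge, so it is the limiting reagent if each target costs one reagent. To test that, we define the reagent draw 0.862: target formed per reagent charged, which is the fraction of substrate found as target times the ratio of the charges.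

draw = target fraction × substrate charge / reagent charge

ochre, 4.00 h: 43.1% × 14 mM / 7 mM = 0.862

violet, 4.00 h: 38.5% × 1.8 mM / 7 mM = 0.0990

At one reagent per target, ochre would keep 0.138 of its reagent at that reading and violet 0.901. Even so, from 2.00 h to 4.00 h ochre gained 11 percentage points and violet 9.3 points, so ochre gained no less than violet. We therefore do not read the draw as reagent spent, and we keep the reagent at 7.00 mM in noon, winter and dawn. Our own check is on dawn: with ochre's fraction at 4.00 h, its draw is 0.616, less than the charge even on the one-to-one count.

The forecast agrees that “reagent is not being used up stoichiometrically”. For 6.0 h it gives 0.49 mM, 1.26 mM and 4.5 mM of target, a row that rises all the way.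

The flasks give 0.474 mM, 1.22 mM and 4.59 mM, a row that rises all the way, and the forecast's row and shape both stand within the tolerance.

    substrate + reagent → intermediate A (k = 51.0 M⁻¹ h⁻¹)
    intermediate A ⇌ intermediate B (K = 2.30, k = 0.440 h⁻¹)
    substrate ⇌ target (K = 10.0, k = 0.270 h⁻¹)
    reagent ⇌ dormant form (K = 4.50, k = 0.150 h⁻¹)
    target ⇌ isomer of the product (K = 0.530, k = 0.0270 h⁻¹)

At 6.00 h the draw in dawn is 0.656, while dawn's reagent charge stands as 0.539 in intermediate A and intermediate B together, 0.296 in dormant form and 16.5% free. In noon at 6.00 h, with forward steps compared, reagent enters dormant form 34 times as fast as it enters intermediate A.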